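**Retrosynthetic overview**

- Feature: each benzene ring is C1(CH2 linker)–C2(H)–C3(cyclopentyl)–C4(OH)–C5(OH)–C6(H), i.e. three alkyne pairs C1≡C2, C3≡C4 and C5≡C6 with the two oxygenated carbons adjacent. The quaternary C1' (S; C2' = CMe2, C3'–C5' = CH2) is C1 of camphoric acid after loss of the C3 carboxyl.
- Target ⇒ bis(benzoxadisilole): the four aryl C–O bonds (C4 and C5 of both rings) come from aryl C–Si bonds by oxidation.
- Bis(benzoxadisilole) ⇒ hexa-1,5-diyne + 2 × HC≡C–SiMe2–O–SiMe2–C≡C–R by a two-directional Ru-catalysed (2+2+2) cycloaddition. At each end the oxadisilole ring closes first (C4–C5), then the benzene ring (C6–C1, C2–C3).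
- Tethered diyne ⇒ (S)-1-ethynyl-1,2,2-trimethylcyclopentane + ClMe2Si–O–SiMe2Cl + HC≡CMgBr. The alkyne ⇒ (1S,3R)-camphoric acid: C3 carboxyl removed by Barton decarboxylation, C1 carboxyl homologated to C≡CH, C1 untouched.

Key step: step 8

Assumption: both stereocentres of the target are read as S, which is the C1 configuration of (1S,3R)-(−)-camphoric acid (carboxyl → alkynyl → aryl keeps the highest CIP rank at C1); this acid, hexa-1,5-diyne, 1,3-dichloro-1,1,3,3-tetramethyldisiloxane and ethynylmagnesium bromide in THF are taken as purchasable.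

**Route**

Step 1
Reactants: 1 (1S,3R)-(−)-camphoric acid
Product: 2 dimethyl (1S,3R)-1,2,2-trimethylcyclopentane-1,3-dicarboxylate
Conditions: MeI, K2CO3, DMF, rt to 40 °C
Reagents that add atoms: iodomethane, CI
Why: O-Alkylation of both carboxylates (SN2 at methyl) esterifies the hindered tertiary C1 carboxyl as well, which a Fischer esterification would leave largely free, and touches no stereocentre.

Step 2
Reactants: 2 dimethyl (1S,3R)-1,2,2-trimethylcyclopentane-1,3-dicarboxylate
Product: 3 (1R,3S)-3-(methoxycarbonyl)-2,2,3-trimethylcyclopentane-1-carboxylic acid (camphoric acid with C1 as methyl ester and C3 as free acid)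
Conditions: KOH (1.1 equiv), MeOH–H2O, reflux; then aq. HCl
Reagents that add atoms: potassium hydroxide, [K+].[OH-]
Why: Saponification (BAc2) should occur only at the secondary C3 ester, because the C1 ester sits between the quaternary C1 and the CMe2 group (the classical behaviour of camphoric diesters); any epimerisation at C3 is of no consequence since that centre becomes CH2 in step 3.

Step 3
Reactants: 3 (1R,3S)-3-(methoxycarbonyl)-2,2,3-trimethylcyclopentane-1-carboxylic acid
Product: 6 methyl (S)-1,2,2-trimethylcyclopentane-1-carboxylate, via acid chloride 4 (not isolated), via Barton ester 5 (not isolated)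
Conditions: (COCl)2, cat. DMF, CH2Cl2, 0 °C to rt; then sodium pyrithione, cat. DMAP, t-BuSH, PhMe, 80 °C, hν (W lamp)
Reagents that add atoms: none
Why: Barton reductive decarboxylation: the thiohydroxamate ester 5 fragments under light to CO2 and the secondary C3 radical, which takes hydrogen from t-BuSH in a chain, so C3 becomes CH2 while the quaternary stereocentre, now the only one, is not touched.

Step 4
Reactants: 6 methyl (S)-1,2,2-trimethylcyclopentane-1-carboxylate
Product: 7 [(S)-1,2,2-trimethylcyclopentyl]methanol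
Conditions: LiAlH4, THF, 0 °C to reflux; Fieser work-up
Reagents that add atoms: none
Why: Hydride reduction of the ester to the primary alcohol with LiAlH4; the neopentyl position slows the addition, hence reflux, but no other reducible group is present.

Step 5
Reactants: 7 [(S)-1,2,2-trimethylcyclopentyl]methanol
Product: 8 (S)-1,2,2-trimethylcyclopentane-1-carbaldehyde
Conditions: Dess–Martin periodinane, CH2Cl2, rt; volatile product, concentrated cold
Reagents that add atoms: none
Why: Dess–Martin oxidation of the primary neopentyl alcohol stops at the aldehyde, which has no α-hydrogen and therefore cannot enolise or lose configuration.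

Step 6
Reactants: 8 (S)-1,2,2-trimethylcyclopentane-1-carbaldehyde
Product: 9 (S)-1-ethynyl-1,2,2-trimethylcyclopentane
Conditions: dimethyl (1-diazo-2-oxopropyl)phosphonate, K2CO3, MeOH, 0 °C to rt; pentane extraction, careful concentration
Reagents that add atoms: dimethyl (1-diazo-2-oxopropyl)phosphonate, CC(=O)C(=[N+]=[N-])P(=O)(OC)OC
Why: Ohira–Bestmann variant of the Seyferth–Gilbert homologation: methanolysis of the reagent gives the diazomethylphosphonate anion, which adds to the non-enolisable aldehyde, and the diazoalkene formed loses N2 with a 1,2-hydride shift to give the terminal alkyne with the stereocentre untouched.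

Step 7
Reactants: 9 (S)-1-ethynyl-1,2,2-trimethylcyclopentane; 10 1,3-dichloro-1,1,3,3-tetramethyldisiloxane (4 equiv); 11 ethynylmagnesium bromide (1.3 equiv)
Product: 14 1-ethynyl-1,1,3,3-tetramethyl-3-{[(S)-1,2,2-trimethylcyclopentyl]ethynyl}disiloxane, via lithium acetylide 12 (not isolated), via chlorodisiloxane 13 (not isolated)
Conditions: n-BuLi, THF, −78 °C; cannulated into 10, THF, −78 °C to rt; excess 10 removed in vacuo; then 11, THF, 0 °C to rt; aq. NH4Cl
Reagents that add atoms: none
Why: Nucleophilic substitution at silicon: the lithium acetylide 12, added to an excess of the dichlorodisiloxane, replaces one chloride (13), and after the excess is stripped off the remaining Si–Cl is replaced by the ethynyl Grignard reagent, which gives the unsymmetrical diyne without a statistical mixture.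

Step 8
Reactants: 14 1-ethynyl-1,1,3,3-tetramethyl-3-{[(S)-1,2,2-trimethylcyclopentyl]ethynyl}disiloxane (2.4 equiv); 15 hexa-1,5-diyne (1.0 equiv)
Product: 17 1,2-bis{1,1,3,3-tetramethyl-7-[(S)-1,2,2-trimethylcyclopentyl]-1,3-dihydrobenzo[c][1,2,5]oxadisilol-5-yl}ethane, via mono-cycloadduct 16 (not isolated)
Conditions: Cp*RuCl(cod) (10 mol %), ClCH2CH2Cl, 40 °C, 14 added by syringe pump over 8 h to 15 and catalyst, then 60 °C
Reagents that add atoms: none
Why: Proposed new method: Cp*RuCl should couple the two alkynes of 14 oxidatively into a ruthenacycle in which the silicon-bearing carbons C4 and C5 are joined, which closes the five-membered C–Si–O–Si–C oxadisilole ring; a terminal alkyne of 15 then inserts at the unsubstituted α-carbon (C6) and reductive elimination closes the benzene ring, a (2+2+2) closure that runs at one end of 15 (16) and then at the other (17). The closest known reaction type is the Cp*RuCl(cod)-catalysed cycloaddition of unsymmetrical carbon-, ether- or boronate-tethered 1,6-diynes with terminal alkynes, which gives meta-substituted arenes; a disiloxane tether and a tert-alkyl diyne terminus have not been shown. No stereocentre is formed, and the quaternary C1' is a spectator because no bond to it is made or broken. Regioselectivity is needed (CH2 of 15 at C1, meta to the cyclopentyl) and should be secured by the tert-alkyl group, which lets only the unsubstituted alkyne carbon of 15 bond to C3. Chemoselectivity for cross- over homo-coupling is needed and rests on the tether (intramolecular oxidative coupling of 14 should outrun coupling of two alkynes of 15, which cannot chelate as a 1,5-diyne) and on slow addition of 14, so that free 14 does not accumulate beside the ruthenacycle.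

Step 9
Reactants: 17 1,2-bis{1,1,3,3-tetramethyl-7-[(S)-1,2,2-trimethylcyclopentyl]-1,3-dihydrobenzo[c][1,2,5]oxadisilol-5-yl}ethane
Product: 19 5,5'-(ethane-1,2-diyl)bis{3-[(S)-1,2,2-trimethylcyclopentyl]benzene-1,2-diol}, via tetrakis(aryl silyl ether) 18 (not isolated)
Conditions: 30% H2O2, KF, KHCO3, THF–MeOH, 50 °C, Ar; then Na2S2O3, dil. HCl
Reagents that add atoms: hydrogen peroxide, OO
Why: Tamao–Fleming oxidation: fluoride and hydroperoxide make the silicon atoms hypercoordinate, each aryl group migrates from silicon to the peroxide oxygen so that C–O forms at the carbon that carried silicon (18), and the aryl silyl ethers are hydrolysed in the medium to the two catechols; the quaternary centres are not involved.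

**Compound list**

1 | (1S,3R)-(−)-camphoric acid | OC(=O)[C@@]1(C)CC[C@@H](C(=O)O)C1(C)C | starting material
2 | dimethyl (1S,3R)-1,2,2-trimethylcyclopentane-1,3-dicarboxylate | COC(=O)[C@@]1(C)CC[C@@H](C(=O)OC)C1(C)C | intermediate
3 | (1R,3S)-3-(methoxycarbonyl)-2,2,3-trimethylcyclopentane-1-carboxylic acid | COC(=O)[C@@]1(C)CC[C@@H](C(=O)O)C1(C)C | intermediate
4 | methyl (1S,3R)-3-(chlorocarbonyl)-1,2,2-trimethylcyclopentane-1-carboxylate (acid chloride) | COC(=O)[C@@]1(C)CC[C@@H](C(=O)Cl)C1(C)C | intermediate
5 | methyl (1S,3R)-1,2,2-trimethyl-3-{[(2-thioxopyridin-1(2H)-yl)oxy]carbonyl}cyclopentane-1-carboxylate (Barton ester) | COC(=O)[C@@]1(C)CC[C@@H](C(=O)ON2C=CC=CC2=S)C1(C)C | intermediate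
6 | methyl (S)-1,2,2-trimethylcyclopentane-1-carboxylate | COC(=O)[C@@]1(C)CCCC1(C)C | intermediate
7 | [(S)-1,2,2-trimethylcyclopentyl]methanol | OC[C@@]1(C)CCCC1(C)C | intermediate
8 | (S)-1,2,2-trimethylcyclopentane-1-carbaldehyde | O=C[C@@]1(C)CCCC1(C)C | intermediate
9 | (S)-1-ethynyl-1,2,2-trimethylcyclopentane | C#C[C@@]1(C)CCCC1(C)C | intermediate
10 | 1,3-dichloro-1,1,3,3-tetramethyldisiloxane | C[Si](C)(Cl)O[Si](C)(C)Cl | starting material
11 | ethynylmagnesium bromide | C#C[Mg]Br | starting material
12 | lithium [(S)-1,2,2-trimethylcyclopentyl]acetylide | [Li]C#C[C@@]1(C)CCCC1(C)C | intermediate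
13 | 1-chloro-1,1,3,3-tetramethyl-3-{[(S)-1,2,2-trimethylcyclopentyl]ethynyl}disiloxane | C[Si](C)(Cl)O[Si](C)(C)C#C[C@@]1(C)CCCC1(C)C | intermediate
14 | 1-ethynyl-1,1,3,3-tetramethyl-3-{[(S)-1,2,2-trimethylcyclopentyl]ethynyl}disiloxane | C#C[Si](C)(C)O[Si](C)(C)C#C[C@@]1(C)CCCC1(C)C | intermediate
15 | hexa-1,5-diyne | C#CCCC#C | starting material
16 | 5-(but-3-yn-1-yl)-1,1,3,3-tetramethyl-7-[(S)-1,2,2-trimethylcyclopentyl]-1,3-dihydrobenzo[c][1,2,5]oxadisilole (mono-cycloadduct) | C#CCCc1cc([C@@]2(C)CCCC2(C)C)c2c(c1)[Si](C)(C)O[Si]2(C)C | intermediate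
17 | 1,2-bis{1,1,3,3-tetramethyl-7-[(S)-1,2,2-trimethylcyclopentyl]-1,3-dihydrobenzo[c][1,2,5]oxadisilol-5-yl}ethane | C[Si]1(C)O[Si](C)(C)c2c([C@@]3(C)CCCC3(C)C)cc(CCc3cc4c(c([C@@]5(C)CCCC5(C)C)c3)[Si](C)(C)O[Si]4(C)C)cc21 | intermediate
18 | 1,2-bis{2,2,4,4-tetramethyl-6-[(S)-1,2,2-trimethylcyclopentyl]benzo[f][1,3,5,2,4]trioxadisilepin-8-yl}ethane (each catechol bridged O–SiMe2–O–SiMe2–O) | C[Si]1(C)O[Si](C)(C)Oc2c(O1)cc(CCc1cc3O[Si](C)(C)O[Si](C)(C)Oc3c([C@@]3(C)CCCC3(C)C)c1)cc2[C@@]1(C)CCCC1(C)C | intermediate
19 | 5,5'-(ethane-1,2-diyl)bis{3-[(S)-1,2,2-trimethylcyclopentyl]benzene-1,2-diol} (CNP0144189.1) | CC1(C)CCC[C@]1(C)c1cc(CCc2cc(O)c(O)c([C@@]3(C)CCCC3(C)C)c2)cc(O)c1O | target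

**Step count**

Total steps: 9. Longest linear sequence: 9 steps (1 → 19); compounds 10, 11 and 15 are bought.

**Steps most likely to fail**

1. Step 8, the cycloaddition.
- What may go wrong: the oxidative coupling may not start, because the tert-alkyl terminus is pressed against the Cp* ligand or because the long Si–O–Si tether holds the alkynes too far apart. The ruthenacycle may be intercepted by the ethynylsilane end of a second molecule of 14 (homo-coupling). Insertion may take the ortho sense at one of the two ends.
- Fallback (known chemistry): it sets out from alkyne 9 and hexa-1,5-diyne 15 and returns to the route at the target 19. It keeps a cyclotrimerisation, so a failure caused by the tert-alkyl terminus alone would persist, but it replaces the disiloxane tether and the ethynylsilane by a temporary boronate tether for which the three-component reaction is established.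
- Deprotonation of 9 (n-BuLi), addition to B(OiPr)3 and treatment with HCl in ether should give the alkynylboronate diisopropyl {[(S)-1,2,2-trimethylcyclopentyl]ethynyl}boronate F1.
- With propargyl alcohol, F1 exchanges one isopropoxy group in the flask to the boronate-tethered diyne F2. Cp*RuCl(cod) in ClCH2CH2Cl should then join two molecules of F2 to the two alkynes of 15 (the alkynylboronate / propargyl alcohol / terminal alkyne cyclotrimerisation) to give the bis(benzoxaborole) F3, with boron on C4 and the CH2O group on C5.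
- Oxidation of crude F3 (H2O2, NaOH) should give the bis(salicyl alcohol) F4, MnO2 the bis(salicylaldehyde) F5, and Dakin oxidation (H2O2, NaOH) the catechol 19.

2. Step 9, the fourfold oxidation.
- What may go wrong: incomplete aryl migration at the C4–Si bond, which lies next to the tert-alkyl group; protodesilylation of the ortho-silylphenol formed after the first oxidation; over-oxidation of the catechol to the o-quinone in basic peroxide.
- Fallback: it sets out from 17 and returns at 19, replacing oxidative C–Si cleavage by ipso-halogenation and ether chemistry.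
- ICl in CH2Cl2 at 0 °C should convert the four aryl–Si bonds by ipso-iododesilylation into the tetraiodide 1,2-bis{3,4-diiodo-5-[(S)-1,2,2-trimethylcyclopentyl]phenyl}ethane F6.
- Ullmann methoxylation (NaOMe, CuI, DMF–MeOH, 110 °C) should give the tetramethyl ether F7.
- BBr3 in CH2Cl2 (−78 to 0 °C) should cleave the four methyl ethers to 19.

3. Step 7, the unsymmetrical disiloxane.
- What may go wrong: double substitution of 10; scrambling of the Si–O–Si link when the acetylide or the Grignard reagent attacks silicon with loss of a silanolate, which would give symmetrical disiloxanes.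
- Fallback: it sets out from the lithium acetylide 12 and from 11 and returns at 14, building the Si–O–Si link last under amine base.
- 12 with excess Me2SiCl2 should give the chlorosilane chloro(dimethyl){[(S)-1,2,2-trimethylcyclopentyl]ethynyl}silane F8. Hydrolysis (H2O, Et3N, Et2O, 0 °C) should give the silanol F9.
- 11 with excess Me2SiCl2 should give chloro(ethynyl)dimethylsilane F10.
- Condensation of F9 with F10 (Et3N, cat. DMAP, CH2Cl2) should give 14.

**Further compounds**

F1 | step 8 | diisopropyl {[(S)-1,2,2-trimethylcyclopentyl]ethynyl}boronate | CC(C)OB(OC(C)C)C#C[C@@]1(C)CCCC1(C)C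
F2 | step 8 | isopropyl prop-2-yn-1-yl {[(S)-1,2,2-trimethylcyclopentyl]ethynyl}boronate | CC(C)OB(OCC#C)C#C[C@@]1(C)CCCC1(C)C
F3 | step 8 | 1,2-bis{1-isopropoxy-7-[(S)-1,2,2-trimethylcyclopentyl]-1,3-dihydro-2,1-benzoxaborol-5-yl}ethane | CC(C)OB1OCc2cc(CCc3cc4COB(OC(C)C)c4c([C@@]4(C)CCCC4(C)C)c3)cc([C@@]3(C)CCCC3(C)C)c12
F4 | step 8 | 1,2-bis{4-hydroxy-3-(hydroxymethyl)-5-[(S)-1,2,2-trimethylcyclopentyl]phenyl}ethane | OCc1cc(CCc2cc(CO)c(O)c([C@@]3(C)CCCC3(C)C)c2)cc([C@@]2(C)CCCC2(C)C)c1O
F5 | step 8 | 5,5'-(ethane-1,2-diyl)bis{2-hydroxy-3-[(S)-1,2,2-trimethylcyclopentyl]benzaldehyde} | O=Cc1cc(CCc2cc(C=O)c(O)c([C@@]3(C)CCCC3(C)C)c2)cc([C@@]2(C)CCCC2(C)C)c1O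
F6 | step 9 | 1,2-bis{3,4-diiodo-5-[(S)-1,2,2-trimethylcyclopentyl]phenyl}ethane | Ic1cc(CCc2cc(I)c(I)c([C@@]3(C)CCCC3(C)C)c2)cc([C@@]2(C)CCCC2(C)C)c1I
F7 | step 9 | 1,2-bis{3,4-dimethoxy-5-[(S)-1,2,2-trimethylcyclopentyl]phenyl}ethane | COc1cc(CCc2cc(OC)c(OC)c([C@@]3(C)CCCC3(C)C)c2)cc([C@@]2(C)CCCC2(C)C)c1OC
F8 | step 7 | chloro(dimethyl){[(S)-1,2,2-trimethylcyclopentyl]ethynyl}silane | C[Si](C)(Cl)C#C[C@@]1(C)CCCC1(C)C
F9 | step 7 | dimethyl{[(S)-1,2,2-trimethylcyclopentyl]ethynyl}silanol | C[Si](C)(O)C#C[C@@]1(C)CCCC1(C)C
F10 | step 7 | chloro(ethynyl)dimethylsilane | C#C[Si](C)(C)Cl
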